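The two hydroxyquinones are each cut into a four-carbon 1-methoxyallenyl ketone and a two-carbon oxalyl unit. In ring A (C1=O, C2–OH, C3–chain, C4=O, C5–OMe, C6–Me) the vicinal pair C1(=O)–C2(OH) is a latent 1,2-dione flanked by C6 and C3. The key step delivers it as the acyl-anion equivalent ethyl 1,3-dithiane-2-carboxylate: conjugate addition to the allene centre makes C6–C1 (polarity reversal) and Dieckmann closure makes C2–C3. Ring B forms the same way in the same flask from a bis(allenyl ketone). Which allene terminus carries the chain fixes the methoxy position of each ring; Hg(ClO4)2-mediated hydrolysis of the two dithioketals then gives the target.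

Key step: step 5

Assumption: compounds 1, 2, 7, 8 and 13 are taken as purchasable; 6 and 12 carry a stereogenic allene axis and are used as racemates.

Step 1
Reactants: 1 15-bromopentadecanoic acid; 2 3-methoxyprop-1-yne
Product: 3 18-methoxyoctadec-16-ynoic acid
Conditions: 2 (3 equiv), n-BuLi (2.9 equiv), THF/DMPU, −78 °C; add 1, −78 °C → rt; 1 M HCl
Reagents that add atoms: none
Why: The lithium acetylide of 2 should displace the primary bromide of the lithium carboxylate of 1 (SN2 acetylide alkylation in a dipolar medium), one equivalent of acetylide serving only to deprotonate the acid.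

Step 2
Reactants: 3 18-methoxyoctadec-16-ynoic acid
Product: 5 N,18-dimethoxy-N-methyloctadec-16-ynamide, via acyl imidazolide 4 (not isolated)
Conditions: CDI, CH2Cl2, rt; then MeNH(OMe)·HCl, rt
Reagents that add atoms: N,O-dimethylhydroxylamine hydrochloride, CNOC.Cl
Why: Carbonyldiimidazole activation followed by aminolysis is a standard Weinreb amide synthesis and leaves the propargylic ether untouched.

Step 3
Reactants: 5 N,18-dimethoxy-N-methyloctadec-16-ynamide
Product: 6 N,18-dimethoxy-N-methyloctadeca-16,17-dienamide (racemic allene axis)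
Conditions: KOt-Bu (0.2 equiv), DMSO, 20 °C, stopped at the allene stage
Reagents that add atoms: none
Why: Base-catalysed propargyl–allenyl isomerization of a 2-alkynyl methyl ether (1,3-proton shift through the oxygen-stabilised anion) should give the 3-alkyl-1-methoxyallene, with no control of the axis needed.

Step 4
Reactants: 6 N,18-dimethoxy-N-methyloctadeca-16,17-dienamide; 7 methoxyallene (1-methoxypropa-1,2-diene); 8 N-methoxy-N-methylpropanamide
Product: 12 3,21-dimethoxytetracosa-1,2,19,20-tetraene-4,22-dione, via mono-hemiaminal lithium alkoxide 9 (not isolated), via C-lithiated mono-hemiaminal 10 (not isolated), via bis-hemiaminal dilithium alkoxide 11 (not isolated)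
Conditions: 7 (1.1 equiv), n-BuLi (1.05 equiv), THF, −78 °C; add 6, −78 °C; then n-BuLi (1.1 equiv), −78 → −40 °C; then 8 (1.3 equiv), −78 → −20 °C; aq. NH4Cl
Reagents that add atoms: none
Why: This is a Weinreb ketone synthesis run twice in one flask: 1-lithio-1-methoxyallene adds to the amide to give a chelated hemiaminal that should survive α-lithiation of the internal allenyl ether (C–H next to oxygen), whose anion is acylated by 8, and both chelates collapse to ketones only on quench, the ring B allene axis arising as a racemate.

Step 5
Reactants: 12 3,21-dimethoxytetracosa-1,2,19,20-tetraene-4,22-dione; 13 ethyl 1,3-dithiane-2-carboxylate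
Product: 15 7-hydroxy-8-[14-(7-hydroxy-10-methoxy-8-methyl-9-oxo-1,5-dithiaspiro[5.5]undeca-7,10-dien-11-yl)tetradecyl]-10-methoxy-11-methyl-1,5-dithiaspiro[5.5]undeca-7,10-dien-9-one, via bis(Michael adduct) 14 (not isolated)
Conditions: 13 (2.4 equiv), KOt-Bu (2.4 equiv), THF, −40 °C; slow addition of 12; then 40 °C; 1 M HCl, 0 °C
Reagents that add atoms: none
Why: The potassium enolate of 13, a glyoxylate acyl-anion equivalent, should add to the central allene carbon of each 1-methoxyallenyl ketone; γ-protonation of the dienolate turns the allene terminus into the C6 methyl of ring A (the first chain CH2 at ring B) and gives 14, whose α′-enolate then attacks the ester with loss of ethoxide, the acidic 1,3-dione enolate being the thermodynamic sink. The closest known reaction type is the Michael–Claisen annulation of enones with malonates (dimedone synthesis), joined to the established conjugate addition of metalated 1,3-dithiane-2-carboxylates to unsaturated ketones. Each ring closes by a 6-(enolendo)-exo-trig Dieckmann condensation. No stereocenter arises, because both spiro carbons carry a symmetric dithiane, and the racemic allene axis of 12 is destroyed. The step needs 1,4- over 1,2-addition, C- over O-acylation and the Z enone geometry for closure: the soft hindered anion with reversible carbonyl addition secures the first, equilibrating alkoxide conditions the second, and E/Z exchange through the dienolate the third. The methoxy position of each ring is fixed by the substrate, since the oxygen-bearing allene carbon always ends up next to the carbon that received the nucleophile.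

Step 6
Reactants: 15 bis(quinone monodithioketal) from step 5
Product: 16 2-hydroxy-3-[14-(5-hydroxy-2-methoxy-4-methyl-3,6-dioxocyclohexa-1,4-dien-1-yl)tetradecyl]-5-methoxy-6-methylcyclohexa-2,5-diene-1,4-dione (target)
Conditions: Hg(ClO4)2·3H2O (4.4 equiv), CaCO3, THF/H2O (4:1), 0 °C → rt
Reagents that add atoms: water, O
Why: Thiophilic mercury-assisted hydrolysis of the two dithioketals (Corey–Seebach unmasking) should free the carbonyl next to the hydroxyl-bearing carbon of each ring and give the 2-hydroxy-1,4-quinone tautomer directly, with no change of oxidation level.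

Compound list
1 | 15-bromopentadecanoic acid | OC(=O)CCCCCCCCCCCCCCBr | starting material
2 | 3-methoxyprop-1-yne (methyl propargyl ether) | C#CCOC | starting material
3 | 18-methoxyoctadec-16-ynoic acid | COCC#CCCCCCCCCCCCCCCC(=O)O | intermediate
4 | 1-(imidazol-1-yl)-18-methoxyoctadec-16-yn-1-one (acyl imidazolide) | COCC#CCCCCCCCCCCCCCCC(=O)n1ccnc1 | intermediate
5 | N,18-dimethoxy-N-methyloctadec-16-ynamide | COCC#CCCCCCCCCCCCCCCC(=O)N(C)OC | intermediate
6 | N,18-dimethoxy-N-methyloctadeca-16,17-dienamide (racemic allene axis) | COC=C=CCCCCCCCCCCCCCCC(=O)N(C)OC | intermediate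
7 | methoxyallene (1-methoxypropa-1,2-diene) | COC=C=C | starting material
8 | N-methoxy-N-methylpropanamide | CCC(=O)N(C)OC | starting material
9 | lithium 3,21-dimethoxy-4-[methoxy(methyl)amino]henicosa-1,2,19,20-tetraen-4-olate (racemic) | COC=C=CCCCCCCCCCCCCCCC(O[Li])(N(C)OC)C(OC)=C=C | intermediate
10 | 21-lithio derivative of 9 (C–Li at the methoxy-bearing allene carbon; racemic) | COC([Li])=C=CCCCCCCCCCCCCCCC(O[Li])(N(C)OC)C(OC)=C=C | intermediate
11 | dilithium 3,21-dimethoxy-4,22-bis[methoxy(methyl)amino]tetracosa-1,2,19,20-tetraene-4,22-diolate (stereoisomer mixture) | CCC(O[Li])(N(C)OC)C(OC)=C=CCCCCCCCCCCCCCCC(O[Li])(N(C)OC)C(OC)=C=C | intermediate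
12 | 3,21-dimethoxytetracosa-1,2,19,20-tetraene-4,22-dione (racemic allene axis at C19–C21) | CCC(=O)C(OC)=C=CCCCCCCCCCCCCCCC(=O)C(OC)=C=C | intermediate
13 | ethyl 1,3-dithiane-2-carboxylate | CCOC(=O)C1SCCCS1 | starting material
14 | diethyl 2,2′-(3,21-dimethoxy-4,22-dioxotetracosa-2,20-diene-2,20-diyl)bis(1,3-dithiane-2-carboxylate) (E/Z mixture, equilibrating) | CCC(=O)C(OC)=C(C1(C(=O)OCC)SCCCS1)CCCCCCCCCCCCCCCC(=O)C(OC)=C(C)C2(C(=O)OCC)SCCCS2 | intermediate
15 | 7-hydroxy-8-[14-(7-hydroxy-10-methoxy-8-methyl-9-oxo-1,5-dithiaspiro[5.5]undeca-7,10-dien-11-yl)tetradecyl]-10-methoxy-11-methyl-1,5-dithiaspiro[5.5]undeca-7,10-dien-9-one (no stereocenter) | COC1=C(C)C2(SCCCS2)C(O)=C(CCCCCCCCCCCCCCC3=C(OC)C(=O)C(C)=C(O)C34SCCCS4)C1=O | intermediate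
16 | 2-hydroxy-3-[14-(5-hydroxy-2-methoxy-4-methyl-3,6-dioxocyclohexa-1,4-dien-1-yl)tetradecyl]-5-methoxy-6-methylcyclohexa-2,5-diene-1,4-dione (no stereocenter) | COC1=C(C)C(=O)C(O)=C(CCCCCCCCCCCCCCC2=C(OC)C(=O)C(C)=C(O)C2=O)C1=O | target

Total step count: 6. Longest linear sequence: 6 steps (1 → 3 → 5 → 6 → 12 → 15 → 16).

Steps most likely to fail

Step 5. Under base, the α′-enolate of one allenyl ketone may add to another molecule of 12 (oligomerisation), or the sequence may stall at the open-chain adduct. The fallback separates the two bond formations and makes the first under Lewis acid. It sets out from 12 and 13: 13 is converted with LiN(i-Pr)2 and Me3SiCl into the silyl ketene acetal 2-[ethoxy(trimethylsilyloxy)methylidene]-1,3-dithiane F1. A Mukaiyama–Michael addition of F1 to 12 (TiCl4, CH2Cl2, −78 °C) should give 14, now isolated. A separate Dieckmann closure (NaH, THF, 50 °C) brings the route back at 15.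

Step 4. The first hemiaminal may collapse early, or the two lithiated allenes may exchange protons, which would scramble the acylation. The fallback uses aldehyde electrophiles in separate flasks and oxidises at the end. It sets out from 6: reduction with i-Bu2AlH (THF, −78 °C) should give 18-methoxyoctadeca-16,17-dienal F2. Addition of 1-lithio-1-methoxyallene gives the carbinol 3,21-dimethoxyhenicosa-1,2,19,20-tetraen-4-ol F3. Treatment with n-BuLi (2.2 equiv), then propanal, gives 3,21-dimethoxytetracosa-1,2,19,20-tetraene-4,22-diol F4. Oxidation of both allenyl carbinols with activated MnO2 (CH2Cl2, rt) brings the route back at 12.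

Step 6. Water may attack the methoxy-bearing vinylogous carbon of the thionium intermediate (loss of methanol instead of sulfur), or the metal may bind the hydroxyquinone. The fallback avoids sulfur and sets out from 12. The annulation is run with the lithium enolate of 2,2-dimethyl-1,3-dioxolan-4-one (LiN(SiMe3)2, THF, −78 °C → rt), a glycolate donor one oxidation level lower. Michael addition, Dieckmann closure with loss of acetone and tautomerisation should give 3-[14-(3,5,6-trihydroxy-2-methoxy-4-methylphenyl)tetradecyl]-5-methoxy-6-methylbenzene-1,2,4-triol F5. Stirring F5 in EtOAc/aq. NaHCO3 under air oxidises both triols to the hydroxyquinones, so the route comes back at 16.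

Further compounds
F1 | step 5 | 2-[ethoxy(trimethylsilyloxy)methylidene]-1,3-dithiane | CCOC(O[Si](C)(C)C)=C1SCCCS1
F2 | step 4 | 18-methoxyoctadeca-16,17-dienal (racemic allene axis) | COC=C=CCCCCCCCCCCCCCCC=O
F3 | step 4 | 3,21-dimethoxyhenicosa-1,2,19,20-tetraen-4-ol (stereoisomer mixture) | C=C=C(OC)C(O)CCCCCCCCCCCCCCC=C=COC
F4 | step 4 | 3,21-dimethoxytetracosa-1,2,19,20-tetraene-4,22-diol (stereoisomer mixture) | C=C=C(OC)C(O)CCCCCCCCCCCCCCC=C=C(OC)C(O)CC
F5 | step 6 | 3-[14-(3,5,6-trihydroxy-2-methoxy-4-methylphenyl)tetradecyl]-5-methoxy-6-methylbenzene-1,2,4-triol | COc1c(C)c(O)c(O)c(CCCCCCCCCCCCCCc2c(OC)c(O)c(C)c(O)c2O)c1O
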